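Target: 1,7-bis(4-hydroxy-3-methoxyphenyl)heptan-3-one (C1 on ring A, C3 the ketone, C7 on ring B). The cuts are C1–C2, then C2–C3, then C6–C7.
Enabling feature: C1 is benzylic and para to the free 4-OH of ring A. Ring A plus C1 is therefore a masked p-quinone methide that accepts C2, the α-carbon of the C3 ketone.
Forward: a Wittig reaction joins ring B–C7 to C6–C3, diimide saturates C6=C7, and acylation of a malonic half ester adds C2 as a β-keto benzyl ester.
Vanillyl alcohol is activated as its benzylic acetate. Mild base then frees the quinone methide, and the keto ester enolate forms C1–C2 by 1,6-addition.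
One hydrogenolysis removes both benzyl groups and CO2 is lost. No ring is made, since both arenes are bought.
Stereochemistry: the target has none. The racemic, labile C2 centre of the key product disappears on decarboxylation.

Key step: step 5

Remark: the target SMILES holds no stereocentre and no stereogenic double bond, so the compound is achiral, no enantiomer has to be chosen and no step needs absolute stereocontrol.
Convention: simple metal salts (carboxylates, phenoxides, enolates) of numbered compounds are not numbered apart from the parent compound.

Step 1
Reactants: 1 4-(benzyloxy)-3-methoxybenzaldehyde (O-benzylvanillin); 2 (3-carboxypropyl)triphenylphosphonium bromide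
Product: 4 (E/Z)-5-[4-(benzyloxy)-3-methoxyphenyl]pent-4-enoic acid, via phosphorane carboxylate 3 (not isolated)
Conditions: 2 (1.3 equiv), KOtBu (2.6 equiv), THF, 0 °C; then 1, 0 °C to rt; 1 M HCl work-up
Reagents that add atoms: potassium tert-butoxide, CC(C)(C)[O-].[K+] (only the K+ counter-ion of 3)
Why: Wittig olefination of a non-enolisable aromatic aldehyde with the non-stabilised ylide 3, whose carboxylate is a spectator once two equivalents of base are used, and the alkene geometry is irrelevant because C6=C7 is saturated in step 2.

Step 2
Reactants: 4 (E/Z)-5-[4-(benzyloxy)-3-methoxyphenyl]pent-4-enoic acid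
Product: 5 5-[4-(benzyloxy)-3-methoxyphenyl]pentanoic acid
Conditions: TsNHNH2 (excess, in portions), aq NaOAc, DME, reflux; 1 M HCl work-up
Reagents that add atoms: none
Why: Diimide reduction (concerted syn transfer of two hydrogens from HN=NH made in situ) should saturate the 1,2-disubstituted C=C and cannot cleave the aryl benzyl ether, which a palladium-catalysed hydrogenation would put at risk.

Step 3
Reactants: 5 5-[4-(benzyloxy)-3-methoxyphenyl]pentanoic acid; 6 mono-benzyl malonate (3-(benzyloxy)-3-oxopropanoic acid)
Product: 9 benzyl 7-[4-(benzyloxy)-3-methoxyphenyl]-3-oxoheptanoate, via acyl imidazolide 7 (not isolated), via acylmalonic half ester 8 (not isolated)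
Conditions: 5, CDI, THF, rt; then 6, MgCl2, Et3N (premixed in THF), rt to 40 °C; 1 M HCl work-up
Reagents that add atoms: 1,1'-carbonyldiimidazole, O=C(n1ccnc1)n1ccnc1 (only the imidazolyl group of 7)
Why: Masamune–Brooks homologation, in which the acyl imidazolide 7 C-acylates the chelated magnesium enolate of the half ester 6 and the acylmalonate 8 loses CO2, should give the β-keto benzyl ester in one flask without touching the benzyl ether.

Step 4
Reactants: 10 vanillyl alcohol (4-(hydroxymethyl)-2-methoxyphenol)
Product: 11 4-hydroxy-3-methoxybenzyl acetate (vanillyl acetate, phenol free)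
Conditions: vinyl acetate, Novozym 435 (immobilised CAL-B), MTBE, 35 °C; filter, evaporate below 30 °C, use at once
Reagents that add atoms: vinyl acetate, C=COC(C)=O
Why: Lipase-catalysed irreversible transesterification with an enol ester acylates the primary benzylic hydroxyl and does not accept the phenol, as in the enzymatic preparation of vanillyl esters, and the neutral medium avoids premature ionisation of 11.

Step 5
Reactants: 9 benzyl 7-[4-(benzyloxy)-3-methoxyphenyl]-3-oxoheptanoate; 11 4-hydroxy-3-methoxybenzyl acetate
Product: 13 benzyl 7-[4-(benzyloxy)-3-methoxyphenyl]-2-(4-hydroxy-3-methoxybenzyl)-3-oxoheptanoate (racemic at C2), via p-quinone methide 12 (not isolated)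
Conditions: 9 (2 equiv), Cs2CO3 (1.2 equiv), dry MeCN, 0 °C to rt; 11 in MeCN added over several hours (syringe pump); aq NH4Cl; unreacted 9 recovered by chromatography
Reagents that add atoms: none
Why: Carbonate deprotonates the free para phenol of 11 and the phenoxide expels the benzylic acetate by 1,6-elimination, the same event that drives self-immolative 4-hydroxybenzyl linkers and the decay of vanillyl esters, so that 12 should form at or below room temperature, whereas expulsion of hydroxide from 10 itself would call for strong heating or for acid that would also switch on Friedel–Crafts attack on the electron-rich rings. The caesium enolate of 9 then adds through C2 to the exocyclic methylene C1 of 12, and the return of aromaticity in ring A makes this C1–C2 bond formation irreversible; the closest known reaction type is the 1,6-conjugate addition of malonates and β-keto esters to p-quinone methides released in situ from 4-hydroxybenzyl acetates, sulfones or alcohols. No ring closes, and the single new stereocentre (C2) is formed racemic without any controlling element, stays configurationally labile between two carbonyl groups and is deleted in step 6. Site selectivity for C2 over C4 is secured by the ester, which makes the C2–H bonds more acidic than the C4–H bonds by roughly ten pKa units, so carbonate generates only the doubly stabilised enolate. C- over O-alkylation follows from reversibility, because a 4-hydroxybenzyl enol ether or aryl ether re-ionises to 12 under the same base while the C-adduct cannot. Mono- over bis-benzylation and capture in preference to oligomerisation of 12 rest on slow addition of 11 to an excess of 9, whose unsubstituted enolate is less hindered and is favoured in the proton exchange with 13, and the benzyl ether keeps ring B from competing as a phenoxide nucleophile.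

Step 6
Reactants: 13 benzyl 7-[4-(benzyloxy)-3-methoxyphenyl]-2-(4-hydroxy-3-methoxybenzyl)-3-oxoheptanoate
Product: 15 1,7-bis(4-hydroxy-3-methoxyphenyl)heptan-3-one (target), via beta-keto acid 14 (not isolated)
Conditions: H2 (1 atm), 10% Pd/C, EtOAc/EtOH, rt; filter, then 50 °C
Reagents that add atoms: none
Why: Palladium-catalysed hydrogenolysis cleaves the benzyl ester and the aryl benzyl ether in one operation, and the α-substituted β-keto acid 14 decarboxylates through the usual six-membered transition state on gentle warming, which removes the C2 centre and leaves the dialkyl ketone and both guaiacol rings unchanged.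

Compound list
1 | 4-(benzyloxy)-3-methoxybenzaldehyde (O-benzylvanillin) | O=Cc1ccc(OCc2ccccc2)c(OC)c1 | starting material
2 | (3-carboxypropyl)triphenylphosphonium bromide | OC(=O)CCC[P+](c1ccccc1)(c1ccccc1)c1ccccc1.[Br-] | starting material
3 | potassium 4-(triphenyl-λ5-phosphanylidene)butanoate (phosphorane carboxylate, not isolated) | [K+].[O-]C(=O)CCC=P(c1ccccc1)(c1ccccc1)c1ccccc1 | intermediate
4 | (E/Z)-5-[4-(benzyloxy)-3-methoxyphenyl]pent-4-enoic acid (mixture of alkene isomers, hence no double-bond descriptor) | OC(=O)CCC=Cc1ccc(OCc2ccccc2)c(OC)c1 | intermediate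
5 | 5-[4-(benzyloxy)-3-methoxyphenyl]pentanoic acid | OC(=O)CCCCc1ccc(OCc2ccccc2)c(OC)c1 | intermediate
6 | mono-benzyl malonate (3-(benzyloxy)-3-oxopropanoic acid) | OC(=O)CC(=O)OCc1ccccc1 | starting material
7 | 1-{5-[4-(benzyloxy)-3-methoxyphenyl]pentanoyl}imidazole (acyl imidazolide, not isolated) | O=C(CCCCc1ccc(OCc2ccccc2)c(OC)c1)n1ccnc1 | intermediate
8 | 2-[(benzyloxy)carbonyl]-7-[4-(benzyloxy)-3-methoxyphenyl]-3-oxoheptanoic acid (acylmalonic half ester, present as its magnesium salt, not isolated) | OC(=O)C(C(=O)OCc1ccccc1)C(=O)CCCCc1ccc(OCc2ccccc2)c(OC)c1 | intermediate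
9 | benzyl 7-[4-(benzyloxy)-3-methoxyphenyl]-3-oxoheptanoate | O=C(CC(=O)CCCCc1ccc(OCc2ccccc2)c(OC)c1)OCc1ccccc1 | intermediate
10 | vanillyl alcohol (4-(hydroxymethyl)-2-methoxyphenol) | COc1cc(CO)ccc1O | starting material
11 | 4-hydroxy-3-methoxybenzyl acetate (vanillyl acetate) | COc1cc(COC(C)=O)ccc1O | intermediate
12 | 2-methoxy-4-methylidenecyclohexa-2,5-dien-1-one (p-quinone methide, not isolated) | COC1=CC(=C)C=CC1=O | intermediate
13 | benzyl 7-[4-(benzyloxy)-3-methoxyphenyl]-2-(4-hydroxy-3-methoxybenzyl)-3-oxoheptanoate (racemic at C2) | COc1cc(CC(C(=O)OCc2ccccc2)C(=O)CCCCc2ccc(OCc3ccccc3)c(OC)c2)ccc1O | intermediate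
14 | 2-(4-hydroxy-3-methoxybenzyl)-7-(4-hydroxy-3-methoxyphenyl)-3-oxoheptanoic acid (β-keto acid, racemic, not isolated) | COc1cc(CC(C(O)=O)C(=O)CCCCc2ccc(O)c(OC)c2)ccc1O | intermediate
15 | 1,7-bis(4-hydroxy-3-methoxyphenyl)heptan-3-one (achiral) | COc1cc(CCCCC(=O)CCc2ccc(O)c(OC)c2)ccc1O | target

Total step count: 6. Longest linear sequence: 5 (steps 1, 2, 3, 5, 6). Step 4 lies on the short branch.

Steps most likely to fail

Step 5. The δ-unsubstituted quinone methide may oligomerise or be hydrated by adventitious water faster than the enolate captures it. A second benzylation at C2 may also set in once product accumulates. The fallback sets out from 9 and comes back at 15. It forms the same C1–C2 link by condensation and reduction instead of conjugate addition. A Knoevenagel condensation of 9 with vanillin (COc1cc(C=O)ccc1O; catalytic piperidine/AcOH, toluene, Dean–Stark) should give benzyl 7-[4-(benzyloxy)-3-methoxyphenyl]-2-(4-hydroxy-3-methoxybenzylidene)-3-oxoheptanoate F1. Treatment with H2 and Pd/C then saturates C1=C2 and cleaves both benzyl groups, which gives 14 in the flask. Gentle warming delivers 15.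

Step 4. The benzylic ester may ionise prematurely during concentration or storage, and the acetyl group may slowly migrate to the phenol. Either process would erode the quality of the quinone methide precursor. The fallback sets out from 10 and comes back at 13. It replaces the O-acyl leaving group by a carbon-bound sulfonyl group that tolerates isolation. Treating 10 with sodium p-toluenesulfinate in aqueous formic acid (rt to 40 °C) should give the crystalline 4-hydroxy-3-methoxybenzyl p-tolyl sulfone F2. Added slowly to 9 and Cs2CO3 in MeCN, this sulfone loses sulfinate by 1,6-elimination to the same 12, which is trapped to give 13.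

Step 2. Saturation of the conjugated double bond may stay incomplete, because diimide disproportionates in competition with hydrogen transfer. The remaining alkene would be hard to separate from the product. The fallback sets out from 4 and comes back at 15. It postpones the reduction to the final hydrogenation; the main route reduces early only to keep 9 and 13 isomerically homogeneous. CDI converts 4 into the unsaturated acyl imidazolide F3. The magnesium enolate of 6 is acylated to the unsaturated acylmalonic half ester F4, which loses CO2 to give benzyl (E/Z)-7-[4-(benzyloxy)-3-methoxyphenyl]-3-oxohept-6-enoate F5. Addition of its enolate to 12 (released from 11 as in step 5, where the styrene is inert to the neutral quinone methide under base) gives benzyl (E/Z)-7-[4-(benzyloxy)-3-methoxyphenyl]-2-(4-hydroxy-3-methoxybenzyl)-3-oxohept-6-enoate F6. The closing H2/Pd-C treatment saturates C6=C7 together with the two debenzylations, gives 14 and, after loss of CO2, 15.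

Further compounds
F1 | step 5 | benzyl 7-[4-(benzyloxy)-3-methoxyphenyl]-2-(4-hydroxy-3-methoxybenzylidene)-3-oxoheptanoate (E/Z mixture) | COc1cc(C=C(C(=O)OCc2ccccc2)C(=O)CCCCc2ccc(OCc3ccccc3)c(OC)c2)ccc1O
F2 | step 4 | 4-hydroxy-3-methoxybenzyl p-tolyl sulfone (2-methoxy-4-[(4-methylbenzenesulfonyl)methyl]phenol) | COc1cc(CS(=O)(=O)c2ccc(C)cc2)ccc1O
F3 | step 2 | 1-{(E/Z)-5-[4-(benzyloxy)-3-methoxyphenyl]pent-4-enoyl}imidazole (unsaturated acyl imidazolide) | O=C(CCC=Cc1ccc(OCc2ccccc2)c(OC)c1)n1ccnc1
F4 | step 2 | (E/Z)-2-[(benzyloxy)carbonyl]-7-[4-(benzyloxy)-3-methoxyphenyl]-3-oxohept-6-enoic acid (unsaturated acylmalonic half ester) | OC(=O)C(C(=O)OCc1ccccc1)C(=O)CCC=Cc1ccc(OCc2ccccc2)c(OC)c1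
F5 | step 2 | benzyl (E/Z)-7-[4-(benzyloxy)-3-methoxyphenyl]-3-oxohept-6-enoate | O=C(CC(=O)CCC=Cc1ccc(OCc2ccccc2)c(OC)c1)OCc1ccccc1
F6 | step 2 | benzyl (E/Z)-7-[4-(benzyloxy)-3-methoxyphenyl]-2-(4-hydroxy-3-methoxybenzyl)-3-oxohept-6-enoate (racemic at C2) | COc1cc(CC(C(=O)OCc2ccccc2)C(=O)CCC=Cc2ccc(OCc3ccccc3)c(OC)c2)ccc1O
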